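**Retrosynthetic overview**

1. Feature used: the oxygen on indole C4 stands peri to indole C3, and the oxazole carbon next to the biaryl bond (oxazole C4) is a bare CH. An ester from the C4 oxygen to a carboxyl group on oxazole C4 therefore holds oxazole C5-H over indole C3, and that carboxyl carbon can be removed at the end.
2. Target ⇐ oxazole-4-carboxylic acid (protodecarboxylation, after N-desulfonylation and saponification) ⇐ methyl ester/methyl ether ⇐ seven-membered lactone (methanolysis, O-methylation).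
3. Lactone ⇐ 3-iodoindol-4-yl oxazole-4-carboxylate by intramolecular palladium C-H arylation (indole C3–oxazole C5 bond) ⇐ 6-bromo-1H-indol-4-ol + 2-(5-bromo-1-tosylpyrrol-2-yl)oxazole-4-carboxylic acid.
4. Oxazole acid ⇐ serine amide of 5-bromo-1H-pyrrole-2-carboxylic acid (cyclodehydration, oxidation, N-sulfonylation, ester cleavage).
5. Ring order: pyrrole and indole are bought; the oxazole is built first; the seven-membered lactone is closed in the key step and opened again in the next step.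

Key step: step 8

Assumption: 6-bromo-1H-indol-4-ol and L-serine tert-butyl ester hydrochloride are taken as purchasable; the tert-butyl ester is chosen so that the oxazole acid can be set free with acid while the base-labile N-sulfonyl group stays on the pyrrole. Ts = 4-methylbenzenesulfonyl (tosyl).

**Route**

Step 1
Reactants: 1 5-bromo-1H-pyrrole-2-carboxylic acid; 2 L-serine tert-butyl ester hydrochloride
Product: 3 tert-butyl (2S)-2-[(5-bromo-1H-pyrrole-2-carbonyl)amino]-3-hydroxypropanoate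
Conditions: EDC·HCl, HOBt, i-Pr2NEt, CH2Cl2/DMF, 0 °C → rt
Reagents that add atoms: none
Why: Carbodiimide/HOBt amide coupling, in which the serine amine is far more nucleophilic than its hydroxyl group or the pyrrole N-H; the serine stereocenter is carried over unchanged and is erased in step 2.

Step 2
Reactants: 3 tert-butyl (2S)-2-[(5-bromo-1H-pyrrole-2-carbonyl)amino]-3-hydroxypropanoate
Product: 5 tert-butyl 2-(5-bromo-1H-pyrrol-2-yl)-1,3-oxazole-4-carboxylate, via oxazoline 4 (not isolated)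
Conditions: Deoxo-Fluor [bis(2-methoxyethyl)aminosulfur trifluoride], CH2Cl2, −20 °C; then BrCCl3, DBU, 0 °C → rt
Reagents that add atoms: none
Why: Cyclodehydration of a β-hydroxy amide (the amide oxygen displaces the activated hydroxyl, 5-exo-tet) followed by bromination alpha to the ester and loss of HBr, the standard oxazoline-to-oxazole oxidation for serine-derived oxazole-4-carboxylates.

Step 3
Reactants: 5 tert-butyl 2-(5-bromo-1H-pyrrol-2-yl)-1,3-oxazole-4-carboxylate
Product: 6 tert-butyl 2-(5-bromo-1-tosylpyrrol-2-yl)-1,3-oxazole-4-carboxylate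
Conditions: NaH, TsCl, THF, 0 °C → rt
Reagents that add atoms: p-toluenesulfonyl chloride, Cc1ccc(cc1)S(Cl)(=O)=O
Why: N-sulfonylation of the sodium pyrrolide, whose N-H is acidified by the flanking oxazole and bromine, with the tert-butyl ester inert to NaH.

Step 4
Reactants: 6 tert-butyl 2-(5-bromo-1-tosylpyrrol-2-yl)-1,3-oxazole-4-carboxylate
Product: 7 2-(5-bromo-1-tosylpyrrol-2-yl)-1,3-oxazole-4-carboxylic acid
Conditions: TFA, CH2Cl2, rt
Reagents that add atoms: none
Why: Acidolysis of a tert-butyl ester by alkyl-oxygen cleavage, which leaves the N-sulfonyl group, the C-Br bond and the oxazole untouched.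

Step 5
Reactants: 7 2-(5-bromo-1-tosylpyrrol-2-yl)-1,3-oxazole-4-carboxylic acid; 8 6-bromo-1H-indol-4-ol
Product: 9 6-bromo-1H-indol-4-yl 2-(5-bromo-1-tosylpyrrol-2-yl)-1,3-oxazole-4-carboxylate
Conditions: EDC·HCl, DMAP (cat.), CH2Cl2, argon, 0 °C → rt
Reagents that add atoms: none
Why: Steglich esterification, in which the phenolic hydroxyl is acylated through the acylpyridinium ion while the indole N-H is not nucleophilic enough to compete.

Step 6
Reactants: 9 6-bromo-1H-indol-4-yl 2-(5-bromo-1-tosylpyrrol-2-yl)-1,3-oxazole-4-carboxylate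
Product: 10 6-bromo-3-iodo-1H-indol-4-yl 2-(5-bromo-1-tosylpyrrol-2-yl)-1,3-oxazole-4-carboxylate
Conditions: NIS, DMF, 0 °C, dark; crude product used at once
Reagents that add atoms: N-iodosuccinimide, O=C1CCC(=O)N1I
Why: Electrophilic aromatic iodination at indole C3, the most nucleophilic carbon in the molecule, since the N-sulfonylpyrrole and the oxazole ester are too electron-poor to react.

Step 7
Reactants: 10 6-bromo-3-iodo-1H-indol-4-yl 2-(5-bromo-1-tosylpyrrol-2-yl)-1,3-oxazole-4-carboxylate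
Product: 11 6-bromo-3-iodo-1-tosylindol-4-yl 2-(5-bromo-1-tosylpyrrol-2-yl)-1,3-oxazole-4-carboxylate
Conditions: LiN(SiMe3)2 (1.05 equiv), THF, −78 °C; TsCl, −78 → 0 °C
Reagents that add atoms: p-toluenesulfonyl chloride, Cc1ccc(cc1)S(Cl)(=O)=O
Why: N-sulfonylation of the lithium indolide, formed from the only acidic N-H by a non-nucleophilic amide base at low temperature, where the sulfonyl chloride should be attacked much faster than the aryl ester.

Step 8
Reactants: 11 6-bromo-3-iodo-1-tosylindol-4-yl 2-(5-bromo-1-tosylpyrrol-2-yl)-1,3-oxazole-4-carboxylate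
Product: 12 seven-membered lactone: 6-bromo-1-tosylindole bonded at C3 to C5 of the 2-(5-bromo-1-tosylpyrrol-2-yl)oxazole, with the indole C4 oxygen esterified by the carboxyl group on oxazole C4
Conditions: Pd(OAc)2 (10 mol %), PPh3 (20 mol %), Ag2CO3 (1 equiv), PivOH (30 mol %), DMA (0.01 M), 90 °C
Reagents that add atoms: none
Why: Proposed new method: zerovalent palladium formed from Pd(OAc)2/PPh3 inserts into the indole C3-I bond, silver removes the iodide, the pivalate-bound aryl-palladium species held over the oxazole by the C4-O-C(=O) tether palladates oxazole C5-H by concerted metalation-deprotonation, and reductive elimination from the eight-membered palladacycle forms the indole C3–oxazole C5 bond. The closest known reactions are the ester-tethered intramolecular biaryl couplings of aryl 2-halobenzoates to six-membered benzo[c]chromenones and the intermolecular palladium-catalysed C5-H arylation of 2-substituted oxazole-4-carboxylates; new here is their combination across the indole C3/C4 peri gap with closure of a seven-membered ring. The one new ring, the lactone made of indole C3, C3a, C4, the ester O and C=O, oxazole C4 and oxazole C5, is closed by the aryl-heteroaryl C-C bond itself, the ester having been made beforehand, and seven-membered bridges across indole C3/C4 are geometrically well tolerated. No stereocenter is formed. Site selectivity rests on the tether, which can present only oxazole C5-H (C2 is substituted) to the palladium on C3; chemoselectivity rests on the much faster oxidative addition of the iodide than of the two bromides with a triarylphosphine at moderate temperature; high dilution suppresses intermolecular coupling. The ester has to rotate into its s-cis form to cyclise, which is the main uncertainty and should be reachable at 90 °C as it is in the six-membered cases.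

Step 9
Reactants: 12 seven-membered lactone
Product: 14 methyl 5-(6-bromo-4-methoxy-1-tosylindol-3-yl)-2-(5-bromo-1-tosylpyrrol-2-yl)-1,3-oxazole-4-carboxylate, via sodium phenoxide 13 (not isolated)
Conditions: NaOMe (1.05 equiv), THF/MeOH, 0 °C; then MeI, DMF, 0 °C → rt
Reagents that add atoms: sodium methoxide, C[O-].[Na+]; iodomethane, CI
Why: Transesterification of the strained aryl lactone by one equivalent of methoxide, which ends up as the much less basic phenoxide so that both N-sulfonyl groups are spared, followed by Williamson O-methylation of that phenoxide in the same flask.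

Step 10
Reactants: 14 methyl 5-(6-bromo-4-methoxy-1-tosylindol-3-yl)-2-(5-bromo-1-tosylpyrrol-2-yl)-1,3-oxazole-4-carboxylate
Product: 15 5-(6-bromo-4-methoxy-1H-indol-3-yl)-2-(5-bromo-1H-pyrrol-2-yl)-1,3-oxazole-4-carboxylic acid
Conditions: KOH (excess), MeOH/THF/H2O, 65 °C; then dilute HCl to pH 3–4
Reagents that add atoms: potassium hydroxide, [K+].[OH-]
Why: Saponification of the methyl ester together with nucleophilic cleavage at sulfur of both N-sulfonyl azoles (standard N-detosylation), conditions to which the aryl bromides, the methyl ether and the oxazole are stable.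

Step 11
Reactants: 15 5-(6-bromo-4-methoxy-1H-indol-3-yl)-2-(5-bromo-1H-pyrrol-2-yl)-1,3-oxazole-4-carboxylic acid
Product: 16 5-(6-bromo-4-methoxy-1H-indol-3-yl)-2-(5-bromo-1H-pyrrol-2-yl)-1,3-oxazole (target)
Conditions: Ag2CO3 (20 mol %), AcOH (10 mol %), DMSO, 120 °C
Reagents that add atoms: none
Why: Silver-catalysed protodecarboxylation of a heteroaromatic carboxylic acid (silver carboxylate, loss of CO2 to a heteroaryl-silver species, protonation), favoured here because the carboxyl group sits alpha to the ring nitrogen and next to the bulky, electron-donating indol-3-yl group.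

**Compound list**

1 | 5-bromo-1H-pyrrole-2-carboxylic acid | OC(=O)c1ccc(Br)[nH]1 | starting material
2 | L-serine tert-butyl ester hydrochloride | Cl.N[C@@H](CO)C(=O)OC(C)(C)C | starting material
3 | tert-butyl (2S)-2-[(5-bromo-1H-pyrrole-2-carbonyl)amino]-3-hydroxypropanoate | O=C(N[C@@H](CO)C(=O)OC(C)(C)C)c1ccc(Br)[nH]1 | intermediate
4 | tert-butyl (4S)-2-(5-bromo-1H-pyrrol-2-yl)-4,5-dihydro-1,3-oxazole-4-carboxylate (oxazoline) | CC(C)(C)OC(=O)[C@@H]1COC(c2ccc(Br)[nH]2)=N1 | intermediate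
5 | tert-butyl 2-(5-bromo-1H-pyrrol-2-yl)-1,3-oxazole-4-carboxylate | CC(C)(C)OC(=O)c1coc(-c2ccc(Br)[nH]2)n1 | intermediate
6 | tert-butyl 2-(5-bromo-1-tosylpyrrol-2-yl)-1,3-oxazole-4-carboxylate | CC(C)(C)OC(=O)c1coc(-c2ccc(Br)n2S(=O)(=O)c2ccc(C)cc2)n1 | intermediate
7 | 2-(5-bromo-1-tosylpyrrol-2-yl)-1,3-oxazole-4-carboxylic acid | OC(=O)c1coc(-c2ccc(Br)n2S(=O)(=O)c2ccc(C)cc2)n1 | intermediate
8 | 6-bromo-1H-indol-4-ol | Oc1cc(Br)cc2[nH]ccc12 | starting material
9 | 6-bromo-1H-indol-4-yl 2-(5-bromo-1-tosylpyrrol-2-yl)-1,3-oxazole-4-carboxylate | O=C(Oc1cc(Br)cc2[nH]ccc12)c1coc(-c2ccc(Br)n2S(=O)(=O)c2ccc(C)cc2)n1 | intermediate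
10 | 6-bromo-3-iodo-1H-indol-4-yl 2-(5-bromo-1-tosylpyrrol-2-yl)-1,3-oxazole-4-carboxylate | O=C(Oc1cc(Br)cc2[nH]cc(I)c12)c1coc(-c2ccc(Br)n2S(=O)(=O)c2ccc(C)cc2)n1 | intermediate
11 | 6-bromo-3-iodo-1-tosylindol-4-yl 2-(5-bromo-1-tosylpyrrol-2-yl)-1,3-oxazole-4-carboxylate (key-step precursor) | O=C(Oc1cc(Br)cc2n(S(=O)(=O)c3ccc(C)cc3)cc(I)c12)c1coc(-c2ccc(Br)n2S(=O)(=O)c2ccc(C)cc2)n1 | intermediate
12 | seven-membered lactone bridging indole C4-O and oxazole C4, with the indole C3–oxazole C5 bond in place | O=C1Oc2cc(Br)cc3n(S(=O)(=O)c4ccc(C)cc4)cc(c23)-c2oc(-c3ccc(Br)n3S(=O)(=O)c3ccc(C)cc3)nc12 | intermediate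
13 | sodium 6-bromo-3-[4-(methoxycarbonyl)-2-(5-bromo-1-tosylpyrrol-2-yl)-1,3-oxazol-5-yl]-1-tosylindol-4-olate | [Na+].[O-]c1cc(Br)cc2n(S(=O)(=O)c3ccc(C)cc3)cc(-c3oc(-c4ccc(Br)n4S(=O)(=O)c4ccc(C)cc4)nc3C(=O)OC)c12 | intermediate
14 | methyl 5-(6-bromo-4-methoxy-1-tosylindol-3-yl)-2-(5-bromo-1-tosylpyrrol-2-yl)-1,3-oxazole-4-carboxylate | COC(=O)c1nc(-c2ccc(Br)n2S(=O)(=O)c2ccc(C)cc2)oc1-c1cn(S(=O)(=O)c2ccc(C)cc2)c2cc(Br)cc(OC)c12 | intermediate
15 | 5-(6-bromo-4-methoxy-1H-indol-3-yl)-2-(5-bromo-1H-pyrrol-2-yl)-1,3-oxazole-4-carboxylic acid | OC(=O)c1nc(-c2ccc(Br)[nH]2)oc1-c1c[nH]c2cc(Br)cc(OC)c12 | intermediate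
16 | 5-(6-bromo-4-methoxy-1H-indol-3-yl)-2-(5-bromo-1H-pyrrol-2-yl)-1,3-oxazole | COc1cc(Br)cc2[nH]cc(-c3cnc(-c4ccc(Br)[nH]4)o3)c12 | target

**Step count and risks**

Total step count: 11. Longest linear sequence: 11 steps (1 → 16; indole 8 enters at step 5).

Steps most likely to fail:

1. Step 8 (proposed new method). The aryl-palladium species may fail to palladate the oxazole because the ester does not reach the s-cis geometry, so that protodeiodination or slow oxidative addition at a C-Br bond takes over. The fallback is an intermolecular Negishi coupling; it sets out from 8 and 6 and comes back to the route at 15. Compound 8 is O-methylated (MeI, K2CO3, acetone) to 6-bromo-4-methoxy-1H-indole F1, iodinated at C3 (NIS, DMF, 0 °C) to 6-bromo-3-iodo-4-methoxy-1H-indole F2, and N-sulfonylated (NaH, TsCl, THF, 0 °C) to 6-bromo-3-iodo-4-methoxy-1-tosylindole F3. Ester 6 is zincated at oxazole C5 (TMPZnCl·LiCl, THF, 25 °C) to [4-(tert-butoxycarbonyl)-2-(5-bromo-1-tosylpyrrol-2-yl)-1,3-oxazol-5-yl]zinc chloride F4. Coupling of F4 with F3 (Pd(PPh3)4, THF, 50 °C), selective for the iodide, should give tert-butyl 5-(6-bromo-4-methoxy-1-tosylindol-3-yl)-2-(5-bromo-1-tosylpyrrol-2-yl)-1,3-oxazole-4-carboxylate F5. TFA in CH2Cl2 then gives 5-(6-bromo-4-methoxy-1-tosylindol-3-yl)-2-(5-bromo-1-tosylpyrrol-2-yl)-1,3-oxazole-4-carboxylic acid F6, and KOH in MeOH/THF/H2O at 65 °C removes both sulfonyl groups to give 15.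

2. Step 11. Extrusion of CO2 may be incomplete, or the N-H-free bromopyrrole and indole may degrade during prolonged heating with silver in DMSO. The fallback replaces decarboxylation by decarbonylation; it sets out from 14 and comes back at 16. Ester 14 is reduced (i-Bu2AlH, CH2Cl2, −78 °C) to [5-(6-bromo-4-methoxy-1-tosylindol-3-yl)-2-(5-bromo-1-tosylpyrrol-2-yl)-1,3-oxazol-4-yl]methanol F7 and oxidised (Dess–Martin periodinane, CH2Cl2, rt) to 5-(6-bromo-4-methoxy-1-tosylindol-3-yl)-2-(5-bromo-1-tosylpyrrol-2-yl)-1,3-oxazole-4-carbaldehyde F8. Tsuji–Wilkinson decarbonylation (RhCl(PPh3)3, 1 equiv, benzonitrile, 130 °C) should give 5-(6-bromo-4-methoxy-1-tosylindol-3-yl)-2-(5-bromo-1-tosylpyrrol-2-yl)-1,3-oxazole F9, and KOH in MeOH/THF/H2O at 65 °C then gives 16.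

3. Step 7. Transfer of the oxazole acyl group from the phenol oxygen to the indolide nitrogen, or cleavage of the aryl ester, may compete with N-sulfonylation. The fallback sulfonylates the indole before the ester is made; it sets out from 8 (and uses 7) and comes back at 11. Compound 8 is silylated (TBSCl, imidazole, DMF) to 6-bromo-4-(tert-butyldimethylsilyloxy)-1H-indole F10, iodinated (NIS, DMF, 0 °C) to 6-bromo-4-(tert-butyldimethylsilyloxy)-3-iodo-1H-indole F11, and N-sulfonylated (NaH, TsCl, THF, 0 °C) to 6-bromo-4-(tert-butyldimethylsilyloxy)-3-iodo-1-tosylindole F12. Desilylation (Bu4NF, AcOH, THF, 0 °C) gives 6-bromo-3-iodo-1-tosylindol-4-ol F13, which is esterified with acid 7 (EDC·HCl, DMAP, CH2Cl2) to give 11.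

**Further compounds**

F1 | step 8 | 6-bromo-4-methoxy-1H-indole | COc1cc(Br)cc2[nH]ccc12
F2 | step 8 | 6-bromo-3-iodo-4-methoxy-1H-indole | COc1cc(Br)cc2[nH]cc(I)c12
F3 | step 8 | 6-bromo-3-iodo-4-methoxy-1-tosylindole | COc1cc(Br)cc2n(S(=O)(=O)c3ccc(C)cc3)cc(I)c12
F4 | step 8 | [4-(tert-butoxycarbonyl)-2-(5-bromo-1-tosylpyrrol-2-yl)-1,3-oxazol-5-yl]zinc chloride | CC(C)(C)OC(=O)c1nc(-c2ccc(Br)n2S(=O)(=O)c2ccc(C)cc2)oc1[Zn]Cl
F5 | step 8 | tert-butyl 5-(6-bromo-4-methoxy-1-tosylindol-3-yl)-2-(5-bromo-1-tosylpyrrol-2-yl)-1,3-oxazole-4-carboxylate | CC(C)(C)OC(=O)c1nc(-c2ccc(Br)n2S(=O)(=O)c2ccc(C)cc2)oc1-c1cn(S(=O)(=O)c2ccc(C)cc2)c2cc(Br)cc(OC)c12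
F6 | step 8 | 5-(6-bromo-4-methoxy-1-tosylindol-3-yl)-2-(5-bromo-1-tosylpyrrol-2-yl)-1,3-oxazole-4-carboxylic acid | OC(=O)c1nc(-c2ccc(Br)n2S(=O)(=O)c2ccc(C)cc2)oc1-c1cn(S(=O)(=O)c2ccc(C)cc2)c2cc(Br)cc(OC)c12
F7 | step 11 | [5-(6-bromo-4-methoxy-1-tosylindol-3-yl)-2-(5-bromo-1-tosylpyrrol-2-yl)-1,3-oxazol-4-yl]methanol | OCc1nc(-c2ccc(Br)n2S(=O)(=O)c2ccc(C)cc2)oc1-c1cn(S(=O)(=O)c2ccc(C)cc2)c2cc(Br)cc(OC)c12
F8 | step 11 | 5-(6-bromo-4-methoxy-1-tosylindol-3-yl)-2-(5-bromo-1-tosylpyrrol-2-yl)-1,3-oxazole-4-carbaldehyde | O=Cc1nc(-c2ccc(Br)n2S(=O)(=O)c2ccc(C)cc2)oc1-c1cn(S(=O)(=O)c2ccc(C)cc2)c2cc(Br)cc(OC)c12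
F9 | step 11 | 5-(6-bromo-4-methoxy-1-tosylindol-3-yl)-2-(5-bromo-1-tosylpyrrol-2-yl)-1,3-oxazole | COc1cc(Br)cc2n(S(=O)(=O)c3ccc(C)cc3)cc(-c3cnc(-c4ccc(Br)n4S(=O)(=O)c4ccc(C)cc4)o3)c12
F10 | step 7 | 6-bromo-4-(tert-butyldimethylsilyloxy)-1H-indole | CC(C)(C)[Si](C)(C)Oc1cc(Br)cc2[nH]ccc12
F11 | step 7 | 6-bromo-4-(tert-butyldimethylsilyloxy)-3-iodo-1H-indole | CC(C)(C)[Si](C)(C)Oc1cc(Br)cc2[nH]cc(I)c12
F12 | step 7 | 6-bromo-4-(tert-butyldimethylsilyloxy)-3-iodo-1-tosylindole | CC(C)(C)[Si](C)(C)Oc1cc(Br)cc2n(S(=O)(=O)c3ccc(C)cc3)cc(I)c12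
F13 | step 7 | 6-bromo-3-iodo-1-tosylindol-4-ol | Oc1cc(Br)cc2n(S(=O)(=O)c3ccc(C)cc3)cc(I)c12
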